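**Retrosynthetic overview**

1. Target 20 ⇐ hydrogenolysis of pentabenzyl ether 19 ⇐ double SNAr (C5–O and C7–O) on the 5,7-difluoroflavonol ether 16 with two molecules of benzyl alcohol 17.
2. Feature: on ring A, O5 and O7 sit ortho and para to C4a, which carries the C4 carbonyl, and they flank the C6 chain. Fluorine at C5 and C7 is therefore a carbonyl-activated leaving group, and because the single oxygen of the difluorophenol becomes O1, the carbon between the two fluorines can only be C6.
3. 16 ⇐ cyclodehydration (O1–C2, ring C, the only ring formed) of diketone 15 ⇐ Baker–Venkataraman shift of ester 14 ⇐ phenol 12 + aroyl chloride 13 (ring B bought).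
4. 12 ⇐ MOM-directed ortho-lithiation of 6 and acylation with Weinreb amide 9 (C4a–C4 bond).
5. 6 ⇐ 4-bromo-3,5-difluorophenol 1 (ring A bought): MOM ether, Sonogashira coupling with 2-methylbut-3-yn-2-ol 3, hydrogenation, O-benzylation.

Key step: step 11

Assumption: in DMF the first fluoride to leave is taken to be the one at C7 (para to the carbonyl). Should C5 react first, both monoethers converge on the same diether 19.

**Route**

Step 1
Reactants: 1 4-bromo-3,5-difluorophenol
Product: 2 2-bromo-1,3-difluoro-5-(methoxymethoxy)benzene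
Conditions: MOMCl, i-Pr2NEt, CH2Cl2, 0 °C → rt
Reagents that add atoms: chloromethyl methyl ether (MOMCl), COCCl
Why: O-alkylation of the acidic phenol (Williamson-type acetal formation) installs the MOM group that later directs the ortho-lithiation, and the aryl halides are inert to it.

Step 2
Reactants: 2 2-bromo-1,3-difluoro-5-(methoxymethoxy)benzene; 3 2-methylbut-3-yn-2-ol
Product: 4 4-[2,6-difluoro-4-(methoxymethoxy)phenyl]-2-methylbut-3-yn-2-ol
Conditions: Pd(PPh3)2Cl2 (cat.), CuI (cat.), Et3N, 80 °C
Reagents that add atoms: none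
Why: Sonogashira coupling; the two ortho fluorines make the C–Br bond electron-poor enough for ready oxidative addition to zerovalent palladium, and the free tertiary propargylic alcohol is tolerated.

Step 3
Reactants: 4 4-[2,6-difluoro-4-(methoxymethoxy)phenyl]-2-methylbut-3-yn-2-ol
Product: 5 4-[2,6-difluoro-4-(methoxymethoxy)phenyl]-2-methylbutan-2-ol
Conditions: H2 (1 atm), 10% Pd/C, EtOAc, rt
Reagents that add atoms: none
Why: Heterogeneous catalytic hydrogenation should saturate the alkyne to the 3-hydroxy-3-methylbutyl chain, while aryl C–F bonds, the MOM acetal and the tertiary alcohol are not touched at 1 atm and rt.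

Step 4
Reactants: 5 4-[2,6-difluoro-4-(methoxymethoxy)phenyl]-2-methylbutan-2-ol
Product: 6 2-[3-(benzyloxy)-3-methylbutyl]-1,3-difluoro-5-(methoxymethoxy)benzene
Conditions: 2-benzyloxy-1-methylpyridinium triflate (2 equiv), MgO (2 equiv), PhCF3, 85 °C
Reagents that add atoms: 2-benzyloxy-1-methylpyridinium triflate, C[n+]1ccccc1OCc1ccccc1.[O-]S(=O)(=O)C(F)(F)F
Why: Dudley benzylation transfers a benzyl cation equivalent to the hindered tertiary alcohol under near-neutral conditions, which avoids a tertiary alkoxide that could close a chroman onto an ortho fluoride and spares the acid-labile MOM acetal.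

Step 5
Reactants: 7 benzyloxyacetyl chloride; 8 N,O-dimethylhydroxylamine hydrochloride
Product: 9 2-(benzyloxy)-N-methoxy-N-methylacetamide
Conditions: Et3N (2.2 equiv), CH2Cl2, 0 °C → rt
Reagents that add atoms: none
Why: N-acylation of the hydroxylamine by the acid chloride gives the Weinreb amide needed for a single acyl transfer to an aryllithium.

Step 6
Reactants: 6 2-[3-(benzyloxy)-3-methylbutyl]-1,3-difluoro-5-(methoxymethoxy)benzene; 9 2-(benzyloxy)-N-methoxy-N-methylacetamide
Product: 11 2-(benzyloxy)-1-{3-[3-(benzyloxy)-3-methylbutyl]-2,4-difluoro-6-(methoxymethoxy)phenyl}ethan-1-one, via aryllithium 10 (not isolated)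
Conditions: n-BuLi (1.1 equiv), THF, −78 °C, 1 h; then 9, −78 °C; aq. NH4Cl
Reagents that add atoms: none
Why: Directed ortho-metalation removes the ring hydrogen flanked by OMOM and F (the two such positions are equivalent by symmetry), and the aryllithium adds once to the Weinreb amide through a chelated tetrahedral intermediate that releases the ketone only on quench.

Step 7
Reactants: 11 2-(benzyloxy)-1-{3-[3-(benzyloxy)-3-methylbutyl]-2,4-difluoro-6-(methoxymethoxy)phenyl}ethan-1-one
Product: 12 2-(benzyloxy)-1-{3-[3-(benzyloxy)-3-methylbutyl]-2,4-difluoro-6-hydroxyphenyl}ethan-1-one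
Conditions: HCl (1.25 M in MeOH), THF, rt
Reagents that add atoms: none
Why: Acid-catalysed methanolysis of the MOM acetal, which is especially labile ortho to the ketone, should free the phenol under dilute acid at rt that leaves the tertiary benzyl ether and the aryl fluorides alone.

Step 8
Reactants: 12 2-(benzyloxy)-1-{3-[3-(benzyloxy)-3-methylbutyl]-2,4-difluoro-6-hydroxyphenyl}ethan-1-one; 13 4-(benzyloxy)benzoyl chloride
Product: 14 2-[(benzyloxy)acetyl]-4-[3-(benzyloxy)-3-methylbutyl]-3,5-difluorophenyl 4-(benzyloxy)benzoate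
Conditions: Et3N, DMAP (cat.), CH2Cl2, 0 °C → rt
Reagents that add atoms: none
Why: DMAP-catalysed O-acylation of the acidic phenol gives the aryl ester that carries ring B and sets up the acyl shift.

Step 9
Reactants: 14 2-[(benzyloxy)acetyl]-4-[3-(benzyloxy)-3-methylbutyl]-3,5-difluorophenyl 4-(benzyloxy)benzoate
Product: 15 2-(benzyloxy)-1-{3-[3-(benzyloxy)-3-methylbutyl]-2,4-difluoro-6-hydroxyphenyl}-3-[4-(benzyloxy)phenyl]propane-1,3-dione (racemic at C2, in equilibrium with its enol and cyclic hemiketal)
Conditions: LiN(SiMe3)2 (3 equiv), THF, −78 → −20 °C; aq. NH4Cl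
Reagents that add atoms: none
Why: Baker–Venkataraman rearrangement: the ketone enolate attacks the neighbouring aryl ester through a six-membered transition state (O→C acyl shift), and the bulky non-nucleophilic silylamide at low temperature should not displace the ketone-activated fluorides.

Step 10
Reactants: 15 2-(benzyloxy)-1-{3-[3-(benzyloxy)-3-methylbutyl]-2,4-difluoro-6-hydroxyphenyl}-3-[4-(benzyloxy)phenyl]propane-1,3-dione
Product: 16 3-(benzyloxy)-6-[3-(benzyloxy)-3-methylbutyl]-2-[4-(benzyloxy)phenyl]-5,7-difluoro-4H-chromen-4-one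
Conditions: p-TsOH·H2O (0.1 equiv), toluene, 60 °C
Reagents that add atoms: none
Why: Acid-catalysed cyclodehydration closes ring C (phenol oxygen onto the aroyl carbonyl, then loss of water through an oxocarbenium ion stabilised by the ring oxygen and the 4-benzyloxyphenyl group), an ionisation far easier than that of the tertiary benzyl ether under catalytic acid.

Step 11
Reactants: 16 3-(benzyloxy)-6-[3-(benzyloxy)-3-methylbutyl]-2-[4-(benzyloxy)phenyl]-5,7-difluoro-4H-chromen-4-one; 17 benzyl alcohol (two molecules enter the product)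
Product: 19 3,5,7-tris(benzyloxy)-6-[3-(benzyloxy)-3-methylbutyl]-2-[4-(benzyloxy)phenyl]-4H-chromen-4-one, via 7-benzyloxy-5-fluoro monoether 18 (not isolated)
Conditions: BnOH (6 equiv), NaH (5 equiv), THF, 0 °C; then 16, DMF, rt → 60 °C
Reagents that add atoms: benzyl alcohol (second equivalent), OCc1ccccc1
Why: Sodium benzyloxide adds to C7 and then to C5 of ring A to give Meisenheimer anions whose charge runs through C4a onto the C4 carbonyl oxygen, and loss of fluoride restores the arene (addition–elimination SNAr). The closest known reaction type is the displacement of fluoride by alkoxides in 5,7-difluorochromones and in ortho- and para-fluoroaryl ketones. No ring is closed and no stereocenter is formed; two C–O bonds are made, each from one molecule of benzyl alcohol, so two molecules of the alcohol end up in the product. The step needs complete double substitution at two positions that flank the C6 chain, the second on a ring that already carries one new donor oxygen, which is why an excess of alkoxide, a dipolar aprotic solvent and gentle heating are planned. It also needs the pyranone to survive: addition of benzyloxide at C2 is reversible (a ring-opened phenoxide recloses and expels benzyloxide) whereas fluoride loss is not, and water is excluded so that no hydroxide can cleave the ring. The tertiary oxygen is a benzyl ether, so no side-chain alkoxide can close a chroman on C5 or C7.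

Step 12
Reactants: 19 3,5,7-tris(benzyloxy)-6-[3-(benzyloxy)-3-methylbutyl]-2-[4-(benzyloxy)phenyl]-4H-chromen-4-one
Product: 20 3,5,7-trihydroxy-6-(3-hydroxy-3-methylbutyl)-2-(4-hydroxyphenyl)-4H-chromen-4-one (CNP0250430.0)
Conditions: H2 (1 atm), 10% Pd/C, THF/MeOH, rt
Reagents that add atoms: none
Why: Hydrogenolysis of the five benzyl C–O bonds on palladium should free the four phenols and the tertiary alcohol, while the flavonol C2=C3 bond and the tertiary C–O bond are not reduced under these conditions.

**Compound list**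

1 | 4-bromo-3,5-difluorophenol | Oc1cc(F)c(Br)c(F)c1 | starting material
2 | 2-bromo-1,3-difluoro-5-(methoxymethoxy)benzene | COCOc1cc(F)c(Br)c(F)c1 | intermediate
3 | 2-methylbut-3-yn-2-ol | CC(C)(O)C#C | starting material
4 | 4-[2,6-difluoro-4-(methoxymethoxy)phenyl]-2-methylbut-3-yn-2-ol | COCOc1cc(F)c(C#CC(C)(C)O)c(F)c1 | intermediate
5 | 4-[2,6-difluoro-4-(methoxymethoxy)phenyl]-2-methylbutan-2-ol | COCOc1cc(F)c(CCC(C)(C)O)c(F)c1 | intermediate
6 | 2-[3-(benzyloxy)-3-methylbutyl]-1,3-difluoro-5-(methoxymethoxy)benzene | COCOc1cc(F)c(CCC(C)(C)OCc2ccccc2)c(F)c1 | intermediate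
7 | benzyloxyacetyl chloride | O=C(Cl)COCc1ccccc1 | starting material
8 | N,O-dimethylhydroxylamine hydrochloride | CNOC.Cl | starting material
9 | 2-(benzyloxy)-N-methoxy-N-methylacetamide | CON(C)C(=O)COCc1ccccc1 | intermediate
10 | {3-[3-(benzyloxy)-3-methylbutyl]-2,4-difluoro-6-(methoxymethoxy)phenyl}lithium (formed in the flask, not isolated) | [Li]c1c(OCOC)cc(F)c(CCC(C)(C)OCc2ccccc2)c1F | intermediate
11 | 2-(benzyloxy)-1-{3-[3-(benzyloxy)-3-methylbutyl]-2,4-difluoro-6-(methoxymethoxy)phenyl}ethan-1-one | COCOc1cc(F)c(CCC(C)(C)OCc2ccccc2)c(F)c1C(=O)COCc1ccccc1 | intermediate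
12 | 2-(benzyloxy)-1-{3-[3-(benzyloxy)-3-methylbutyl]-2,4-difluoro-6-hydroxyphenyl}ethan-1-one | Oc1cc(F)c(CCC(C)(C)OCc2ccccc2)c(F)c1C(=O)COCc1ccccc1 | intermediate
13 | 4-(benzyloxy)benzoyl chloride | O=C(Cl)c1ccc(OCc2ccccc2)cc1 | starting material
14 | 2-[(benzyloxy)acetyl]-4-[3-(benzyloxy)-3-methylbutyl]-3,5-difluorophenyl 4-(benzyloxy)benzoate | O=C(Oc1cc(F)c(CCC(C)(C)OCc2ccccc2)c(F)c1C(=O)COCc1ccccc1)c1ccc(OCc2ccccc2)cc1 | intermediate
15 | 2-(benzyloxy)-1-{3-[3-(benzyloxy)-3-methylbutyl]-2,4-difluoro-6-hydroxyphenyl}-3-[4-(benzyloxy)phenyl]propane-1,3-dione (racemic at C2) | O=C(c1ccc(OCc2ccccc2)cc1)C(OCc1ccccc1)C(=O)c1c(O)cc(F)c(CCC(C)(C)OCc2ccccc2)c1F | intermediate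
16 | 3-(benzyloxy)-6-[3-(benzyloxy)-3-methylbutyl]-2-[4-(benzyloxy)phenyl]-5,7-difluoro-4H-chromen-4-one | CC(C)(OCc1ccccc1)CCc1c(F)cc2oc(-c3ccc(OCc4ccccc4)cc3)c(OCc3ccccc3)c(=O)c2c1F | intermediate
17 | benzyl alcohol | OCc1ccccc1 | starting material
18 | 3,7-bis(benzyloxy)-6-[3-(benzyloxy)-3-methylbutyl]-2-[4-(benzyloxy)phenyl]-5-fluoro-4H-chromen-4-one (formed in the flask, not isolated) | CC(C)(OCc1ccccc1)CCc1c(OCc2ccccc2)cc2oc(-c3ccc(OCc4ccccc4)cc3)c(OCc3ccccc3)c(=O)c2c1F | intermediate
19 | 3,5,7-tris(benzyloxy)-6-[3-(benzyloxy)-3-methylbutyl]-2-[4-(benzyloxy)phenyl]-4H-chromen-4-one | CC(C)(OCc1ccccc1)CCc1c(OCc2ccccc2)cc2oc(-c3ccc(OCc4ccccc4)cc3)c(OCc3ccccc3)c(=O)c2c1OCc1ccccc1 | intermediate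
20 | 3,5,7-trihydroxy-6-(3-hydroxy-3-methylbutyl)-2-(4-hydroxyphenyl)-4H-chromen-4-one | CC(C)(O)CCc1c(O)cc2oc(-c3ccc(O)cc3)c(O)c(=O)c2c1O | target

**Step count and risks**

Total step count: 12. Longest linear sequence: 11 steps (steps 1–4 and 6–12); step 5 is a one-step side branch.

Steps most likely to fail:

1. Step 11. The reaction may stall after the first substitution, because the remaining fluoride at C5 is hindered and sits on a ring made more electron-rich by the new ether. The heating needed to force it may instead let the alkoxide degrade the pyranone through attack at C2. Fallback: the route sets out from 16, and one equivalent of sodium benzyloxide in THF at 0 °C should stop at the monoether 18, which is isolated. Compound 18 is then treated with (E)-benzaldoxime and K2CO3 in DMSO at 80 °C, a hydroxide surrogate. The oximate, a less basic alpha-effect nucleophile, displaces the C5 fluoride to give the O-aryl oxime ether (E)-benzaldehyde O-{3,7-bis(benzyloxy)-6-[3-(benzyloxy)-3-methylbutyl]-2-[4-(benzyloxy)phenyl]-4-oxo-4H-chromen-5-yl}oxime F1. This fragments under the base to benzonitrile and the chelated phenol 3,7-bis(benzyloxy)-6-[3-(benzyloxy)-3-methylbutyl]-2-[4-(benzyloxy)phenyl]-5-hydroxy-4H-chromen-4-one F2. Hydrogenolysis of the four benzyl ethers of F2 under the conditions of step 12 returns to the route at the target 20.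

2. Step 6. Proton transfer from the α-benzyloxy amide to the aryllithium, or slow acyl transfer at −78 °C, may return starting arene. Warming to drive the addition invites loss of LiF from the ortho-fluoro aryllithium and aryne chemistry. Fallback: the route sets out from 6, and the aryllithium 10 is generated as before and trapped at −78 °C with benzyloxyacetaldehyde, a much more electrophilic partner that reacts without warming. This gives the racemic secondary alcohol 2-(benzyloxy)-1-{3-[3-(benzyloxy)-3-methylbutyl]-2,4-difluoro-6-(methoxymethoxy)phenyl}ethan-1-ol F3. Oxidation of F3 with Dess–Martin periodinane in CH2Cl2 returns to the route at ketone 11.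

3. Step 9. The phenoxide set free by the acyl shift, or the amide base, may displace the ketone-activated fluorides of a second molecule and give diaryl ether oligomers, and the acyl shift may be slow at the crowded, doubly ortho-substituted ketone. Fallback: the route sets out from 11, in which the phenol is still masked as its MOM ether. Its lithium enolate (LiN(SiMe3)2, 2.2 equiv, THF, −78 °C) is C-acylated with the acid chloride 13 in a Claisen-type acylation. This gives the MOM-protected diketone 2-(benzyloxy)-1-{3-[3-(benzyloxy)-3-methylbutyl]-2,4-difluoro-6-(methoxymethoxy)phenyl}-3-[4-(benzyloxy)phenyl]propane-1,3-dione F4. HCl in MeOH at rt then removes the MOM group and returns to the route at diketone 15, which is cyclised as in step 10.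

**Further compounds**

F1 | step 11 | (E)-benzaldehyde O-{3,7-bis(benzyloxy)-6-[3-(benzyloxy)-3-methylbutyl]-2-[4-(benzyloxy)phenyl]-4-oxo-4H-chromen-5-yl}oxime | CC(C)(OCc1ccccc1)CCc1c(OCc2ccccc2)cc2oc(-c3ccc(OCc4ccccc4)cc3)c(OCc3ccccc3)c(=O)c2c1O/N=C/c1ccccc1
F2 | step 11 | 3,7-bis(benzyloxy)-6-[3-(benzyloxy)-3-methylbutyl]-2-[4-(benzyloxy)phenyl]-5-hydroxy-4H-chromen-4-one | CC(C)(OCc1ccccc1)CCc1c(OCc2ccccc2)cc2oc(-c3ccc(OCc4ccccc4)cc3)c(OCc3ccccc3)c(=O)c2c1O
F3 | step 6 | 2-(benzyloxy)-1-{3-[3-(benzyloxy)-3-methylbutyl]-2,4-difluoro-6-(methoxymethoxy)phenyl}ethan-1-ol (racemic) | COCOc1cc(F)c(CCC(C)(C)OCc2ccccc2)c(F)c1C(O)COCc1ccccc1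
F4 | step 9 | 2-(benzyloxy)-1-{3-[3-(benzyloxy)-3-methylbutyl]-2,4-difluoro-6-(methoxymethoxy)phenyl}-3-[4-(benzyloxy)phenyl]propane-1,3-dione (racemic) | COCOc1cc(F)c(CCC(C)(C)OCc2ccccc2)c(F)c1C(=O)C(OCc1ccccc1)C(=O)c1ccc(OCc2ccccc2)cc1
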